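**Retrosynthetic overview** (locants: cyclopentanone C1 = C=O, C2, C3, C4 = quaternary C–CH3, C5 = CH bearing the cyclopropane; C9' = benzylic CH)
1. Macrocarpal N ⇐ cyclopentenone 20 (hydrogenation) ⇐ 1,4-keto aldehyde 18 (aldol condensation, C2–C3 bond); the cyclopentanone is the last ring formed.
2. 18 ⇐ Nef reaction of 17 ⇐ γ-nitro aldehyde 8 (as its enamine) + ortho-quinone methide 15 (formal [4+2]; C4–C9' bond, quaternary and benzylic centres; a lactol ring carries the aldehyde temporarily).
3. Key step: 8 ⇐ propanal + nitroalkene 6. The nitroalkene is an α-keto cation (enolonium) equivalent, so the C4–C5 bond joins two carbons that are each α to a carbonyl of the 1,4-dicarbonyl array; the catalyst sets C5.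
4. 6 ⇐ nitroethane (acetyl anion equivalent, C1–C5 bond) + keto aldehyde 3 ⇐ ozonolysis of (+)-2-carene, which supplies the cis-cyclopropane with both stereocentres and the 3-oxobutyl chain; 15 ⇐ diformylphloroglucinol + 3-methylbutanal, stored as the pyrrolidine Mannich base 13.
5. Ring order: cyclopropane (chiral pool) → lactol dihydropyran (temporary) → cyclopentanone.

Assumption: 2,4,6-trihydroxybenzene-1,3-dicarbaldehyde (9) is taken as a purchasable building block.

Step 1
Reactants: 1 (+)-2-carene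
Product: 3 (1S,3R)-2,2-dimethyl-3-(3-oxobutyl)cyclopropane-1-carbaldehyde, via secondary ozonide 2 (not isolated)
Conditions: O3, CH2Cl2, −78 °C; then Me2S, −78 °C to rt
Reagents that add atoms: ozone, O=[O+][O-]
Why: Criegee ozonolysis with reductive work-up cleaves the only C=C bond while the cyclopropane is inert, so both cyclopropane stereocentres (cis arrangement) and the 3-oxobutyl chain of the target come unchanged from the chiral pool.

Step 2
Reactants: 3 (1S,3R)-2,2-dimethyl-3-(3-oxobutyl)cyclopropane-1-carbaldehyde; 4 nitroethane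
Product: 6 4-[(1R,3R)-2,2-dimethyl-3-[(E)-2-nitroprop-1-en-1-yl]cyclopropyl]butan-2-one, via nitro alcohol 5 (not isolated)
Conditions: basic Al2O3, EtNO2 (5 equiv), 0 °C to rt; then CH2Cl2, 40 °C
Reagents that add atoms: none
Why: Henry (nitroaldol) condensation in which the nitronate of nitroethane, an acetyl anion equivalent for C1, adds to the aldehyde much faster than to the methyl ketone and alumina-mediated loss of water gives the more stable (E)-nitroalkene; no new stereocentre remains.

Step 3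
Reactants: 6 4-[(1R,3R)-2,2-dimethyl-3-[(E)-2-nitroprop-1-en-1-yl]cyclopropyl]butan-2-one; 7 propanal
Product: 8 (2R,3R)-3-[(1R,3R)-2,2-dimethyl-3-(3-oxobutyl)cyclopropyl]-2-methyl-4-nitropentanal
Conditions: (S)-α,α-diphenylprolinol trimethylsilyl ether (20 mol%), 4-nitrophenol (20 mol%), propanal (3 equiv), toluene, rt
Reagents that add atoms: none
Why: Enamine-catalysed asymmetric Michael addition to a nitroalkene that serves as an α-keto cation (enolonium) equivalent, so the new C4–C5 bond joins two carbons that are both α to a carbonyl of the later 1,4-dicarbonyl array; the (S)-catalyst shields one enamine face and the usual synclinal transition state gives the syn adduct with the cyclopropyl-bearing carbon (3R) under catalyst control, because the pseudo-symmetrical cyclopropane directs only weakly.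

Step 4
Reactants: 9 2,4,6-trihydroxybenzene-1,3-dicarbaldehyde; 10 3-methylbutanal; 11 pyrrolidine
Product: 13 2,4,6-trihydroxy-5-[3-methyl-1-(pyrrolidin-1-yl)butyl]benzene-1,3-dicarbaldehyde, via iminium phenolate 12 (not isolated)
Conditions: pyrrolidine (1.1 equiv), 3-methylbutanal (1.1 equiv), EtOH, 0 °C to rt; filter the precipitated inner salt
Reagents that add atoms: none
Why: Mannich (Betti-type) aminoalkylation in which the acidic phenol and pyrrolidine turn the aldehyde into an iminium ion whose phenolate counter-ion attacks through the only free ring carbon of 9, and the racemic Mannich base leaves the solution as an ammonium phenolate inner salt, which stops further reaction.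

Step 5
Reactants: 8 (2R,3R)-3-[(1R,3R)-2,2-dimethyl-3-(3-oxobutyl)cyclopropyl]-2-methyl-4-nitropentanal; 11 pyrrolidine; 13 2,4,6-trihydroxy-5-[3-methyl-1-(pyrrolidin-1-yl)butyl]benzene-1,3-dicarbaldehyde
Product: 17 (3R,4R)-2,5,7-trihydroxy-3-methyl-4-(2-methylpropyl)-3-{(1R)-1-[(1R,3R)-2,2-dimethyl-3-(3-oxobutyl)cyclopropyl]-2-nitropropyl}-3,4-dihydro-2H-chromene-6,8-dicarbaldehyde, via enamine 14 (not isolated), via ortho-quinone methide 15 (not isolated), via aminal 16 (not isolated)
Conditions: pyrrolidine (1.1 equiv), 4 Å MS, toluene, rt; then 13 (1.2 equiv), CHCl3, 50 °C; then aq. NH4Cl, THF, rt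
Reagents that add atoms: water, O
Why: Stork enamine addition to an ortho-quinone methide in the sense of an inverse-electron-demand hetero-Diels–Alder reaction (known for enamines of α-branched aldehydes; the stereochemical outcome here is a model-based expectation): the inner salt 13, which is the resting intermediate of an amine-mediated Knoevenagel condensation, releases (E)-15 by retro-Mannich loss of pyrrolidine while the acidic phenols keep the medium too weakly basic to deprotonate the nitro group, and the (E)-enamine (nitrogen anti to the branched carbon) adds endo with nitrogen beneath the quinone methide oxygen, which places isobutyl cis to the ring methyl and sets the benzylic centre; attack anti to the cyclopropyl group, in the rotamer that turns the hydrogen of the catalyst-set centre toward the vinylic methyl (allylic strain), sets the quaternary centre, while the nitro group keeps C1 masked so that neither aldol closure nor epimerisation of C5 can intervene.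

Step 6
Reactants: 17 (3R,4R)-2,5,7-trihydroxy-3-methyl-4-(2-methylpropyl)-3-{(1R)-1-[(1R,3R)-2,2-dimethyl-3-(3-oxobutyl)cyclopropyl]-2-nitropropyl}-3,4-dihydro-2H-chromene-6,8-dicarbaldehyde
Product: 18 (3R,4R)-2,5,7-trihydroxy-3-methyl-4-(2-methylpropyl)-3-{(1R)-1-[(1R,3R)-2,2-dimethyl-3-(3-oxobutyl)cyclopropyl]-2-oxopropyl}-3,4-dihydro-2H-chromene-6,8-dicarbaldehyde
Conditions: NaOMe (4 equiv), MeOH, 0 °C; then TiCl3 (4 equiv), NH4OAc, H2O/THF, pH 6, 0 °C to rt
Reagents that add atoms: water, O
Why: McMurry variant of the Nef reaction, in which the nitronate is reduced by aqueous TiCl3 to the imine and hydrolysed to the ketone near neutral pH, conditions the lactol, phenols, aryl aldehydes and cyclopropane should tolerate; the quaternary and benzylic centres are untouched.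

Step 7
Reactants: 18 (3R,4R)-2,5,7-trihydroxy-3-methyl-4-(2-methylpropyl)-3-{(1R)-1-[(1R,3R)-2,2-dimethyl-3-(3-oxobutyl)cyclopropyl]-2-oxopropyl}-3,4-dihydro-2H-chromene-6,8-dicarbaldehyde
Product: 20 5-{(1S)-1-[(1R,5R)-5-[(1R,3R)-2,2-dimethyl-3-(3-oxobutyl)cyclopropyl]-1-methyl-4-oxocyclopent-2-en-1-yl]-3-methylbutyl}-2,4,6-trihydroxybenzene-1,3-dicarbaldehyde, via β-hydroxy ketone 19 (not isolated)
Conditions: pyrrolidine (30 mol%), AcOH (30 mol%), toluene, 60 °C
Reagents that add atoms: none
Why: Amine–acid-catalysed intramolecular aldol condensation of the 1,4-keto aldehyde (the lactol opens reversibly) joins methyl carbon C2 to aldehyde carbon C3 in the only five-membered closure available, furan formation being blocked by the quaternary carbon; the ketone α-centre C5 equilibrates to the more stable arrangement with the cyclopropyl group trans to the bulky benzylic substituent, which is the target configuration.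

Step 8
Reactants: 20 5-{(1S)-1-[(1R,5R)-5-[(1R,3R)-2,2-dimethyl-3-(3-oxobutyl)cyclopropyl]-1-methyl-4-oxocyclopent-2-en-1-yl]-3-methylbutyl}-2,4,6-trihydroxybenzene-1,3-dicarbaldehyde
Product: 21 Macrocarpal N
Conditions: H2 (1 atm), 10% Pd/C, Ph2S (1 mol%), Et3N (5 mol%), EtOAc, rt
Reagents that add atoms: none
Why: Heterogeneous catalytic hydrogenation of the disubstituted enone C=C bond over sulfide-poisoned palladium leaves aryl aldehydes, ketones and the cyclopropane intact and creates no stereocentre; any reversible addition of the neighbouring phenol to the enone is drained through the open enone by the trace of amine.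

**Compound list**
1 | (+)-2-carene, (1S,6R)-3,7,7-trimethylbicyclo[4.1.0]hept-2-ene | CC1=C[C@H]2[C@@H](CC1)C2(C)C | starting material
2 | secondary ozonide of 1 (1,2,4-trioxolane across the former C2=C3 bond) | CC12CC[C@@H]3[C@H](C(OO1)O2)C3(C)C | intermediate
3 | (1S,3R)-2,2-dimethyl-3-(3-oxobutyl)cyclopropane-1-carbaldehyde | CC(=O)CC[C@@H]1[C@H](C=O)C1(C)C | intermediate
4 | nitroethane | CC[N+](=O)[O-] | starting material
5 | 4-[(1R,3S)-3-(1-hydroxy-2-nitropropyl)-2,2-dimethylcyclopropyl]butan-2-one (mixture at both new centres) | CC(=O)CC[C@@H]1[C@H](C(O)C(C)[N+](=O)[O-])C1(C)C | intermediate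
6 | 4-[(1R,3R)-2,2-dimethyl-3-[(E)-2-nitroprop-1-en-1-yl]cyclopropyl]butan-2-one | CC(=O)CC[C@@H]1[C@H](/C=C(\C)[N+](=O)[O-])C1(C)C | intermediate
7 | propanal | CCC=O | starting material
8 | (2R,3R)-3-[(1R,3R)-2,2-dimethyl-3-(3-oxobutyl)cyclopropyl]-2-methyl-4-nitropentanal (mixture at C-4) | CC(=O)CC[C@@H]1[C@H]([C@H]([C@@H](C)C=O)C(C)[N+](=O)[O-])C1(C)C | intermediate
9 | 2,4,6-trihydroxybenzene-1,3-dicarbaldehyde (diformylphloroglucinol) | O=Cc1c(O)cc(O)c(C=O)c1O | starting material
10 | 3-methylbutanal | CC(C)CC=O | starting material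
11 | pyrrolidine | C1CCNC1 | starting material
12 | 1-(3-methylbutylidene)pyrrolidin-1-ium 2,4-diformyl-3,5-dihydroxyphenolate (iminium phenolate ion pair) | CC(C)CC=[N+]1CCCC1.[O-]c1cc(O)c(C=O)c(O)c1C=O | intermediate
13 | 2,4,6-trihydroxy-5-[3-methyl-1-(pyrrolidin-1-yl)butyl]benzene-1,3-dicarbaldehyde (racemic Mannich base, isolated as its inner salt) | CC(C)CC(N1CCCC1)c1c(O)c(C=O)c(O)c(C=O)c1O | intermediate
14 | 1-[(1E,3R)-3-[(1R,3R)-2,2-dimethyl-3-(3-oxobutyl)cyclopropyl]-2-methyl-4-nitropent-1-en-1-yl]pyrrolidine (enamine of 8) | CC(=O)CC[C@@H]1[C@H]([C@H](/C(C)=C/N2CCCC2)C(C)[N+](=O)[O-])C1(C)C | intermediate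
15 | (5E)-2,4-dihydroxy-5-(3-methylbutylidene)-6-oxocyclohexa-1,3-diene-1,3-dicarbaldehyde (ortho-quinone methide) | CC(C)C/C=C1\C(O)=C(C=O)C(O)=C(C=O)C1=O | intermediate
16 | (3R,4R)-5,7-dihydroxy-3-methyl-4-(2-methylpropyl)-3-{(1R)-1-[(1R,3R)-2,2-dimethyl-3-(3-oxobutyl)cyclopropyl]-2-nitropropyl}-2-(pyrrolidin-1-yl)-3,4-dihydro-2H-chromene-6,8-dicarbaldehyde (aminal; mixture at C-2 and at the nitro carbon) | CC(=O)CC[C@@H]1[C@H]([C@@H](C(C)[N+](=O)[O-])[C@]2(C)C(N3CCCC3)Oc3c(C=O)c(O)c(C=O)c(O)c3[C@H]2CC(C)C)C1(C)C | intermediate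
17 | (3R,4R)-2,5,7-trihydroxy-3-methyl-4-(2-methylpropyl)-3-{(1R)-1-[(1R,3R)-2,2-dimethyl-3-(3-oxobutyl)cyclopropyl]-2-nitropropyl}-3,4-dihydro-2H-chromene-6,8-dicarbaldehyde (lactol; mixture at C-2 and at the nitro carbon) | CC(=O)CC[C@@H]1[C@H]([C@@H](C(C)[N+](=O)[O-])[C@]2(C)C(O)Oc3c(C=O)c(O)c(C=O)c(O)c3[C@H]2CC(C)C)C1(C)C | intermediate
18 | (3R,4R)-2,5,7-trihydroxy-3-methyl-4-(2-methylpropyl)-3-{(1R)-1-[(1R,3R)-2,2-dimethyl-3-(3-oxobutyl)cyclopropyl]-2-oxopropyl}-3,4-dihydro-2H-chromene-6,8-dicarbaldehyde (lactol form of the 1,4-keto aldehyde; mixture at C-2) | CC(=O)CC[C@@H]1[C@H]([C@@H](C(C)=O)[C@]2(C)C(O)Oc3c(C=O)c(O)c(C=O)c(O)c3[C@H]2CC(C)C)C1(C)C | intermediate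
19 | 5-{(1S)-1-[(1R,2R)-2-[(1R,3R)-2,2-dimethyl-3-(3-oxobutyl)cyclopropyl]-5-hydroxy-1-methyl-3-oxocyclopentyl]-3-methylbutyl}-2,4,6-trihydroxybenzene-1,3-dicarbaldehyde (mixture at the carbinol carbon) | CC(=O)CC[C@@H]1[C@H]([C@H]2C(=O)CC(O)[C@]2(C)[C@H](CC(C)C)c2c(O)c(C=O)c(O)c(C=O)c2O)C1(C)C | intermediate
20 | 5-{(1S)-1-[(1R,5R)-5-[(1R,3R)-2,2-dimethyl-3-(3-oxobutyl)cyclopropyl]-1-methyl-4-oxocyclopent-2-en-1-yl]-3-methylbutyl}-2,4,6-trihydroxybenzene-1,3-dicarbaldehyde | CC(=O)CC[C@@H]1[C@H]([C@H]2C(=O)C=C[C@]2(C)[C@H](CC(C)C)c2c(O)c(C=O)c(O)c(C=O)c2O)C1(C)C | intermediate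
21 | Macrocarpal N, 5-{(1S)-1-[(1R,2R)-2-[(1R,3R)-2,2-dimethyl-3-(3-oxobutyl)cyclopropyl]-1-methyl-3-oxocyclopentyl]-3-methylbutyl}-2,4,6-trihydroxybenzene-1,3-dicarbaldehyde | CC(=O)CC[C@@H]1[C@H]([C@H]2C(=O)CC[C@]2(C)[C@H](CC(C)C)c2c(O)c(C=O)c(O)c(C=O)c2O)C1(C)C | target

**Step count:** 8 steps in total. Longest linear sequence: 7 steps (steps 1, 2, 3, 5, 6, 7, 8 from 1); step 4 is a one-step side branch.

**Steps most likely to fail**

Step 3 (the trisubstituted, β-branched nitroalkene may add too slowly or with poor control). The fallback sets out from 3 and comes back at 8, with the roles of the partners exchanged. Wittig olefination of 3 with 2-(triphenylphosphoranylidene)propanal (toluene, 80 °C, aldehyde-selective) gives (E)-3-[(1S,3R)-2,2-dimethyl-3-(3-oxobutyl)cyclopropyl]-2-methylprop-2-enal F1. Conjugate addition of the nitronate of 4 (tetramethylguanidine, MeCN, 0 °C), now the acetyl anion equivalent attacking the enal, gives 8 as a mixture at the cyclopropyl-bearing carbon. The (3R) isomers are taken on after chromatography; the centre next to the aldehyde does not matter because step 5 rebuilds it.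

Step 5 (hindered enamine, acyclic facial control, aminal chemistry next to aryl aldehydes). The fallback sets out from 8 and comes back at 17. Compound 8 is converted with TBSCl, NaI and Et3N in MeCN into the isolated silyl enol ether tert-butyl{[(1E,3R)-3-[(1R,3R)-2,2-dimethyl-3-(3-oxobutyl)cyclopropyl]-2-methyl-4-nitropent-1-en-1-yl]oxy}dimethylsilane F2; the aqueous NaHCO3 work-up hydrolyses any silyl nitronate back to the nitro group. Heating F2 with Mannich base 13 (CHCl3, 60 °C) traps 15 in a thermal hetero-Diels–Alder reaction that needs no enamine and gives the 2-O-tert-butyldimethylsilyl ether of lactol 17 F3. HF·pyridine in THF then releases 17.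

Step 6 (TiCl3 in the presence of aryl aldehydes; incomplete Nef reaction). The fallback sets out from 17 and comes back at 18. Reduction of the secondary nitro group with SnCl2·2H2O, PhSH and Et3N in MeCN stops at (3R,4R)-2,5,7-trihydroxy-3-{(1R)-1-[(1R,3R)-2,2-dimethyl-3-(3-oxobutyl)cyclopropyl]-2-(hydroxyimino)propyl}-3-methyl-4-(2-methylpropyl)-3,4-dihydro-2H-chromene-6,8-dicarbaldehyde F4. Transoximation with aqueous glyoxylic acid (NaOAc buffer, THF, 40 °C) then gives ketone 18 without any titanium reagent.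

**Further compounds**
F1 | step 3 | (E)-3-[(1S,3R)-2,2-dimethyl-3-(3-oxobutyl)cyclopropyl]-2-methylprop-2-enal | CC(=O)CC[C@@H]1[C@H](/C=C(\C)C=O)C1(C)C
F2 | step 5 | tert-butyl{[(1E,3R)-3-[(1R,3R)-2,2-dimethyl-3-(3-oxobutyl)cyclopropyl]-2-methyl-4-nitropent-1-en-1-yl]oxy}dimethylsilane | CC(=O)CC[C@@H]1[C@H]([C@H](/C(C)=C/O[Si](C)(C)C(C)(C)C)C(C)[N+](=O)[O-])C1(C)C
F3 | step 5 | 2-O-tert-butyldimethylsilyl ether of lactol 17 | CC(=O)CC[C@@H]1[C@H]([C@@H](C(C)[N+](=O)[O-])[C@]2(C)C(O[Si](C)(C)C(C)(C)C)Oc3c(C=O)c(O)c(C=O)c(O)c3[C@H]2CC(C)C)C1(C)C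
F4 | step 6 | (3R,4R)-2,5,7-trihydroxy-3-{(1R)-1-[(1R,3R)-2,2-dimethyl-3-(3-oxobutyl)cyclopropyl]-2-(hydroxyimino)propyl}-3-methyl-4-(2-methylpropyl)-3,4-dihydro-2H-chromene-6,8-dicarbaldehyde | CC(=O)CC[C@@H]1[C@H]([C@@H](C(C)=NO)[C@]2(C)C(O)Oc3c(C=O)c(O)c(C=O)c(O)c3[C@H]2CC(C)C)C1(C)C
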